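The flavonol is cut at ring C. Its C4 carbonyl carbon lies alone between C4a of ring A and the C3=C2 unit that carries ring B, so it is drawn from carbon monoxide, and the O1–C2 bond closes the ring. One palladium-catalysed operation unites a ring A 2-iodophenol (iodine at C4a, between the free O1 hydroxyl and the benzylated C5 oxygen, 7,8-dimethoxy pair in place), CO and the dibenzylated ring B arylacetylene, forming C4a–C4, C4–C3 and O1–C2 and the pyranone ring at once. The 3-hydroxyl follows by C3 lithiation, borylation and oxidation, and one hydrogenolysis frees the three phenols.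

Key step: step 8

Remark: a methoxymethyl (MOM) ether serves as the temporary group on the ring A phenol, because it directs lithiation by chelation and leaves under mild acid that spares the aryl iodide and the benzyl ether. Compounds 1, 9, 11 and 13 are assumed to be purchased.

Step 1
Reactants: 1 3-hydroxy-4,5-dimethoxybenzaldehyde
Product: 2 3,4-dimethoxy-5-(methoxymethoxy)benzaldehyde
Conditions: MOMCl, iPr2NEt, CH2Cl2, 0 °C to rt
Reagents that add atoms: chloromethyl methyl ether (MOMCl), COCCl
Why: O-alkylation of the phenol by the reactive chloromethyl ether under amine base (MOM protection, Williamson type) should proceed without touching the aldehyde.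

Step 2
Reactants: 2 3,4-dimethoxy-5-(methoxymethoxy)benzaldehyde
Product: 4 3,4-dimethoxy-5-(methoxymethoxy)phenol, via aryl formate 3 (not isolated)
Conditions: mCPBA, CH2Cl2, 0 °C to rt; then K2CO3 (cat.), MeOH, rt
Reagents that add atoms: 3-chloroperoxybenzoic acid (mCPBA), O=C(OO)c1cccc(Cl)c1
Why: Baeyer–Villiger oxidation of a trialkoxybenzaldehyde should occur with migration of the electron-rich aryl group to give the formate, which mild methanolysis cleaves while the MOM acetal tolerates both peracid and base.

Step 3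
Reactants: 4 3,4-dimethoxy-5-(methoxymethoxy)phenol
Product: 5 5-(benzyloxy)-1,2-dimethoxy-3-(methoxymethoxy)benzene
Conditions: BnBr, K2CO3, DMF, rt
Reagents that add atoms: benzyl bromide, BrCc1ccccc1
Why: Williamson ether synthesis on an unhindered phenoxide with a benzylic bromide should be clean.

Step 4
Reactants: 5 5-(benzyloxy)-1,2-dimethoxy-3-(methoxymethoxy)benzene
Product: 7 1-(benzyloxy)-2-iodo-4,5-dimethoxy-3-(methoxymethoxy)benzene, via aryllithium 6 (not isolated)
Conditions: n-BuLi, THF, 0 °C; then I2, THF, −78 °C to rt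
Reagents that add atoms: iodine, II; n-butyllithium, [Li]CCCC (lithium only in intermediate 6)
Why: Directed ortho-metalation should take place at the single C–H between the chelating MOM ether and the benzyl ether, since the other ring C–H is flanked only by the benzyl ether and a methoxy group whose methyl is pushed toward it by the neighbouring methoxy, and iodinolysis of the aryllithium then fixes iodine at the future C4a.

Step 5
Reactants: 7 1-(benzyloxy)-2-iodo-4,5-dimethoxy-3-(methoxymethoxy)benzene
Product: 8 3-(benzyloxy)-2-iodo-5,6-dimethoxyphenol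
Conditions: HCl (cat.), MeOH, rt
Reagents that add atoms: none
Why: Acid-catalysed acetal exchange with methanol should remove the MOM group as dimethoxymethane, while the benzyl ether, methyl ethers and aryl iodide are inert to dilute acid at room temperature.

Step 6
Reactants: 9 2,4-dihydroxy-5-methoxybenzaldehyde
Product: 10 2,4-bis(benzyloxy)-5-methoxybenzaldehyde
Conditions: BnBr (excess), K2CO3, DMF, 60 °C
Reagents that add atoms: benzyl bromide, BrCc1ccccc1
Why: Twofold Williamson ether synthesis should succeed because warming with excess bromide also alkylates the hydrogen-bonded 2-hydroxyl.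

Step 7
Reactants: 10 2,4-bis(benzyloxy)-5-methoxybenzaldehyde; 11 dimethyl (1-diazo-2-oxopropyl)phosphonate
Product: 12 1,5-bis(benzyloxy)-2-ethynyl-4-methoxybenzene
Conditions: K2CO3, MeOH/THF, rt
Reagents that add atoms: 11 dimethyl (1-diazo-2-oxopropyl)phosphonate, COP(=O)(OC)C(=[N+]=[N-])C(C)=O
Why: Seyferth–Gilbert homologation in its Ohira–Bestmann form should convert the non-enolisable aryl aldehyde into the terminal alkyne, through methanolytic release of the diazomethylphosphonate anion, olefination, loss of N2 and 1,2-hydrogen shift.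

Step 8
Reactants: 8 3-(benzyloxy)-2-iodo-5,6-dimethoxyphenol; 12 1,5-bis(benzyloxy)-2-ethynyl-4-methoxybenzene; 13 carbon monoxide
Product: 16 5,2',4'-tris(benzyloxy)-7,8,5'-trimethoxyflavone, via ynone 14 (not isolated), via enaminone 15 (not isolated)
Conditions: PdCl2(PPh3)2 (5 mol%), CO (20 bar), Et2NH, 120 °C, autoclave
Reagents that add atoms: 13 carbon monoxide, [C-]#[O+]; diethylamine, CCNCC (diethylamino group only in intermediate 15)
Why: Zerovalent palladium, generated from PdCl2(PPh3)2 by amine and alkyne, should insert into the C4a–I bond of 8, CO insertion gives an aroylpalladium iodide, and amine-assisted alkynyl transfer from 12 with reductive elimination gives ynone 14, forming C4a–C4 and C4–C3. Diethylamine then adds in conjugate fashion at C2 to give enaminone 15, and the phenolic O1 attacks C2 with loss of the amine, so ring C closes as a six-membered pyranone by addition–elimination, formally a 6-endo-dig closure onto the ynone. The closest known reaction type is the palladium-catalysed carbonylative Sonogashira annulation of 2-iodophenols with terminal arylacetylenes in secondary amines, an established flavone synthesis. No stereocentre is formed. The step needs six-membered closure to win over five-membered aurone closure and CO insertion to win over direct alkynylation leading to a benzofuran; the enaminone, electrophilic only at C2, secures the first and the CO pressure the second. The 5,7,8 oxygenation pattern cannot scramble because iodine already sits between the O1 hydroxyl and the C5 benzyloxy group of 8.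

Step 9
Reactants: 16 5,2',4'-tris(benzyloxy)-7,8,5'-trimethoxyflavone
Product: 19 5,2',4'-tris(benzyloxy)-3-hydroxy-7,8,5'-trimethoxyflavone, via 3-lithioflavone 17 (not isolated), via flavon-3-yl boronate 18 (not isolated)
Conditions: LiN(iPr)2, THF, −78 °C; B(OMe)3, −78 °C to rt; then AcOH, 30% H2O2, 0 °C to rt
Reagents that add atoms: hydrogen peroxide, OO; lithium diisopropylamide, [Li]N(C(C)C)C(C)C (lithium only in intermediate 17); trimethyl borate, COB(OC)OC (boron only in intermediate 18)
Why: The C3–H next to the C4 carbonyl is the most acidic site of the flavone, so the known lithiation–borylation–oxidation sequence (boron-to-oxygen 1,2-migration under peroxide) should deliver the 3-hydroxyl while benzyl and methyl ethers stay intact at low temperature.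

Step 10
Reactants: 19 5,2',4'-tris(benzyloxy)-3-hydroxy-7,8,5'-trimethoxyflavone
Product: 20 3,5,2',4'-tetrahydroxy-7,8,5'-trimethoxyflavone (target)
Conditions: H2 (1 atm), Pd/C (10 wt%), EtOAc/MeOH, rt
Reagents that add atoms: none
Why: Catalytic hydrogenolysis should cleave the three benzyl aryl ethers as toluene, while the tetrasubstituted, cross-conjugated C2=C3 bond of the flavonol and the methyl ethers are not reduced under these mild conditions.

Compound list
1 | 3-hydroxy-4,5-dimethoxybenzaldehyde | COc1cc(C=O)cc(O)c1OC | starting material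
2 | 3,4-dimethoxy-5-(methoxymethoxy)benzaldehyde | COCOc1cc(C=O)cc(OC)c1OC | intermediate
3 | 3,4-dimethoxy-5-(methoxymethoxy)phenyl formate | COCOc1cc(OC=O)cc(OC)c1OC | intermediate (not isolated)
4 | 3,4-dimethoxy-5-(methoxymethoxy)phenol | COCOc1cc(O)cc(OC)c1OC | intermediate
5 | 5-(benzyloxy)-1,2-dimethoxy-3-(methoxymethoxy)benzene | COCOc1cc(OCc2ccccc2)cc(OC)c1OC | intermediate
6 | [6-(benzyloxy)-3,4-dimethoxy-2-(methoxymethoxy)phenyl]lithium | COCOc1c([Li])c(OCc2ccccc2)cc(OC)c1OC | intermediate (not isolated)
7 | 1-(benzyloxy)-2-iodo-4,5-dimethoxy-3-(methoxymethoxy)benzene | COCOc1c(I)c(OCc2ccccc2)cc(OC)c1OC | intermediate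
8 | 3-(benzyloxy)-2-iodo-5,6-dimethoxyphenol | COc1cc(OCc2ccccc2)c(I)c(O)c1OC | intermediate (key-step precursor)
9 | 2,4-dihydroxy-5-methoxybenzaldehyde | COc1cc(C=O)c(O)cc1O | starting material
10 | 2,4-bis(benzyloxy)-5-methoxybenzaldehyde | COc1cc(C=O)c(OCc2ccccc2)cc1OCc1ccccc1 | intermediate
11 | dimethyl (1-diazo-2-oxopropyl)phosphonate | COP(=O)(OC)C(=[N+]=[N-])C(C)=O | starting material
12 | 1,5-bis(benzyloxy)-2-ethynyl-4-methoxybenzene | C#Cc1cc(OC)c(OCc2ccccc2)cc1OCc1ccccc1 | intermediate (key-step precursor)
13 | carbon monoxide | [C-]#[O+] | starting material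
14 | 1-[6-(benzyloxy)-2-hydroxy-3,4-dimethoxyphenyl]-3-[2,4-bis(benzyloxy)-5-methoxyphenyl]prop-2-yn-1-one | COc1cc(OCc2ccccc2)c(C(=O)C#Cc2cc(OC)c(OCc3ccccc3)cc2OCc2ccccc2)c(O)c1OC | intermediate (not isolated)
15 | (E)-1-[6-(benzyloxy)-2-hydroxy-3,4-dimethoxyphenyl]-3-[2,4-bis(benzyloxy)-5-methoxyphenyl]-3-(diethylamino)prop-2-en-1-one (drawn E; the geometry of this push–pull alkene is labile and has no consequence) | CCN(CC)/C(=C/C(=O)c1c(O)c(OC)c(OC)cc1OCc1ccccc1)c1cc(OC)c(OCc2ccccc2)cc1OCc1ccccc1 | intermediate (not isolated)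
16 | 5,2',4'-tris(benzyloxy)-7,8,5'-trimethoxyflavone, i.e. 5-(benzyloxy)-2-[2,4-bis(benzyloxy)-5-methoxyphenyl]-7,8-dimethoxy-4H-chromen-4-one | COc1cc(-c2cc(=O)c3c(OCc4ccccc4)cc(OC)c(OC)c3o2)c(OCc2ccccc2)cc1OCc1ccccc1 | intermediate (key-step product)
17 | {5-(benzyloxy)-2-[2,4-bis(benzyloxy)-5-methoxyphenyl]-7,8-dimethoxy-4-oxo-4H-chromen-3-yl}lithium | COc1cc(-c2oc3c(OC)c(OC)cc(OCc4ccccc4)c3c(=O)c2[Li])c(OCc2ccccc2)cc1OCc1ccccc1 | intermediate (not isolated)
18 | dimethyl {5-(benzyloxy)-2-[2,4-bis(benzyloxy)-5-methoxyphenyl]-7,8-dimethoxy-4-oxo-4H-chromen-3-yl}boronate (held as its lithium methoxide ate complex until acidification) | COc1cc(-c2oc3c(OC)c(OC)cc(OCc4ccccc4)c3c(=O)c2B(OC)OC)c(OCc2ccccc2)cc1OCc1ccccc1 | intermediate (not isolated)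
19 | 5,2',4'-tris(benzyloxy)-3-hydroxy-7,8,5'-trimethoxyflavone, i.e. 5-(benzyloxy)-2-[2,4-bis(benzyloxy)-5-methoxyphenyl]-3-hydroxy-7,8-dimethoxy-4H-chromen-4-one | COc1cc(-c2oc3c(OC)c(OC)cc(OCc4ccccc4)c3c(=O)c2O)c(OCc2ccccc2)cc1OCc1ccccc1 | intermediate
20 | 3,5,2',4'-tetrahydroxy-7,8,5'-trimethoxyflavone, i.e. 2-(2,4-dihydroxy-5-methoxyphenyl)-3,5-dihydroxy-7,8-dimethoxy-4H-chromen-4-one (achiral) | COc1cc(-c2oc3c(OC)c(OC)cc(O)c3c(=O)c2O)c(O)cc1O | target

Total step count: 10.
Longest linear sequence: 8 steps (steps 1 to 5, then 8, 9 and 10). The ring B branch (steps 6 and 7) joins at step 8.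

Steps most likely to fail

1. Step 8. Oxidative addition into the C–I bond may be slow, because the bond is hindered by two ortho oxygens and sits on a very electron-rich ring (more so once the phenol is deprotonated). Aminocarbonylation by diethylamine, or direct alkynylation followed by benzofuran formation, could then overtake the desired sequence. The fallback builds the ynone without palladium or CO. It sets out from 5, uses alkyne 12, and comes back to the route at ynone 14 and then at 16.
   - Lithiation of 5 as in step 4, quenched with DMF, should give 6-(benzyloxy)-3,4-dimethoxy-2-(methoxymethoxy)benzaldehyde F1.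
   - Addition of the lithium acetylide of 12 (n-BuLi, THF, −78 °C) should give racemic 1-[6-(benzyloxy)-3,4-dimethoxy-2-(methoxymethoxy)phenyl]-3-[2,4-bis(benzyloxy)-5-methoxyphenyl]prop-2-yn-1-ol F2.
   - MnO2 in CH2Cl2 should oxidise this propargylic alcohol to 1-[6-(benzyloxy)-3,4-dimethoxy-2-(methoxymethoxy)phenyl]-3-[2,4-bis(benzyloxy)-5-methoxyphenyl]prop-2-yn-1-one F3.
   - Catalytic HCl in MeOH should remove the MOM group to give ynone 14. Et2NH in EtOH at 60 °C should then close ring C through enaminone 15 to give 16.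

2. Step 4. The butyllithium may deprotonate the benzylic CH2 of the benzyl ether (with Wittig rearrangement), or metalate the other ring position, so that iodine is lost or misplaced. The fallback introduces iodine before any benzyl group is present, between two strong directing groups. It sets out from 4 and comes back at 7.
   - Carbamoylation of 4 (Et2NCOCl, K2CO3, MeCN, reflux) should give 3,4-dimethoxy-5-(methoxymethoxy)phenyl N,N-diethylcarbamate F4.
   - Carbamate- and MOM-directed lithiation (s-BuLi, TMEDA, THF, −78 °C), then I2, should give 2-iodo-4,5-dimethoxy-3-(methoxymethoxy)phenyl N,N-diethylcarbamate F5.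
   - Hydrolysis (NaOH, EtOH, reflux) should give 2-iodo-4,5-dimethoxy-3-(methoxymethoxy)phenol F6.
   - Benzylation (BnBr, K2CO3, DMF) should give 7.

3. Step 9. C3 deprotonation may be incomplete, the amide base may attack C2 and open the pyranone, or the electron-rich flavonol may be over-oxidised by peroxide. The fallback oxidises the C2=C3 bond directly instead of passing through an anion. It sets out from 16 and comes back at 19.
   - Dimethyldioxirane in acetone/CH2Cl2 at 0 °C should give the racemic 2,3-epoxide 6-(benzyloxy)-1a-[2,4-bis(benzyloxy)-5-methoxyphenyl]-3,4-dimethoxy-1a,7a-dihydro-7H-oxireno[2,3-b]chromen-7-one F7.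
   - Catalytic p-TsOH in CH2Cl2 should open and isomerise the epoxide to flavonol 19.

Further compounds
F1 | step 8 | 6-(benzyloxy)-3,4-dimethoxy-2-(methoxymethoxy)benzaldehyde | COCOc1c(C=O)c(OCc2ccccc2)cc(OC)c1OC
F2 | step 8 | 1-[6-(benzyloxy)-3,4-dimethoxy-2-(methoxymethoxy)phenyl]-3-[2,4-bis(benzyloxy)-5-methoxyphenyl]prop-2-yn-1-ol (racemic) | COCOc1c(C(O)C#Cc2cc(OC)c(OCc3ccccc3)cc2OCc2ccccc2)c(OCc2ccccc2)cc(OC)c1OC
F3 | step 8 | 1-[6-(benzyloxy)-3,4-dimethoxy-2-(methoxymethoxy)phenyl]-3-[2,4-bis(benzyloxy)-5-methoxyphenyl]prop-2-yn-1-one | COCOc1c(C(=O)C#Cc2cc(OC)c(OCc3ccccc3)cc2OCc2ccccc2)c(OCc2ccccc2)cc(OC)c1OC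
F4 | step 4 | 3,4-dimethoxy-5-(methoxymethoxy)phenyl N,N-diethylcarbamate | CCN(CC)C(=O)Oc1cc(OCOC)c(OC)c(OC)c1
F5 | step 4 | 2-iodo-4,5-dimethoxy-3-(methoxymethoxy)phenyl N,N-diethylcarbamate | CCN(CC)C(=O)Oc1cc(OC)c(OC)c(OCOC)c1I
F6 | step 4 | 2-iodo-4,5-dimethoxy-3-(methoxymethoxy)phenol | COCOc1c(I)c(O)cc(OC)c1OC
F7 | step 9 | 6-(benzyloxy)-1a-[2,4-bis(benzyloxy)-5-methoxyphenyl]-3,4-dimethoxy-1a,7a-dihydro-7H-oxireno[2,3-b]chromen-7-one (racemic; the epoxide is cis-fused by necessity) | COc1cc(C23OC2C(=O)c2c(OCc4ccccc4)cc(OC)c(OC)c2O3)c(OCc2ccccc2)cc1OCc1ccccc1
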